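## Retrosynthetic overview
1. Target ⇒ global O-debenzylation of an octabenzyl dimer. Cutting its C4(ring C)–C8(ring D) bond gives two halves that both come from one monomer.
2. The monomer is a 2,3-cis-flavan-3,4-diol held as its cyclic 3,4-phenylboronate. Ionised at C4, it is the upper unit. After C4 captures an acetic acid dianion equivalent, it is the lower, C8-nucleophilic unit.
3. Key disconnection of the monomer: C4–C4a and O1–C2 are cut together ⇒ 3,5-bis(benzyloxy)phenol + trans-epoxy aldehyde + PhB(OH)2. The pyran and dioxaborolane rings close in one operation on a boron template, with retention at C2 (trans-oxirane → 2,3-cis).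
4. Epoxy aldehyde ⇒ asymmetric epoxidation of the E-cinnamaldehyde ⇒ Wittig homologation of 3,4-bis(benzyloxy)benzaldehyde.
5. Ring order: the aromatic rings are bought. The oxirane forms first, then the pyran and dioxaborolane together. This pyran is ring C in one copy and ring F in the other. The boronate rings open again when C4 is substituted.

Assumption: flavan numbering and α/β descriptors are used (upper unit rings A, C, B; lower unit rings D, F, E), and the three starting materials and both enantiomers of the pyrrolidine catalyst are taken as catalogue items.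

## Route

Step 1
Reactants: 1 3,4-bis(benzyloxy)benzaldehyde; 2 (triphenylphosphoranylidene)acetaldehyde
Product: 3 (E)-3-[3,4-bis(benzyloxy)phenyl]prop-2-enal
Conditions: toluene, 80 °C, 16 h
Reagents that add atoms: none
Why: Wittig olefination with a stabilised formyl ylide gives the (E)-enal selectively, and no stereocentre is formed.

Step 2
Reactants: 3 (E)-3-[3,4-bis(benzyloxy)phenyl]prop-2-enal
Product: 4 (2S,3R)-3-[3,4-bis(benzyloxy)phenyl]oxirane-2-carbaldehyde (trans)
Conditions: 35 % aq. H2O2 (1.3 equiv), (S)-2-{bis[3,5-bis(trifluoromethyl)phenyl](trimethylsilyloxy)methyl}pyrrolidine (10 mol %), CH2Cl2, 20 °C; short silica plug, used at once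
Reagents that add atoms: hydrogen peroxide OO
Why: In this organocatalytic iminium–enamine (Weitz–Scheffer type, Jørgensen) epoxidation the bulky arm of the (S)-pyrrolidine shields one face of the E-iminium ion, so hydroperoxide adds to the β carbon from the open face and the enamine closes the trans-oxirane, setting both oxirane carbons as (2S,3R), the future C3 and C2 of each flavan unit.

Step 3
Reactants: 4 (2S,3R)-3-[3,4-bis(benzyloxy)phenyl]oxirane-2-carbaldehyde; 5 3,5-bis(benzyloxy)phenol
Product: 8 (2R,3R,4R)-5,7-bis(benzyloxy)-2-[3,4-bis(benzyloxy)phenyl]chromane-3,4-diyl phenylboronate, via aryloxy(hydroxy)phenylborane 6 (not isolated), via oxiranyl benzodioxaborin 7 (not isolated)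
Conditions: 5, PhB(OH)2 (1.05 equiv), EtCO2H (20 mol %), 4 Å MS, toluene, 20 °C, 1 h; then 4 added over 2 h at 0 °C, 0 → 40 °C
Reagents that add atoms: phenylboronic acid OB(O)c1ccccc1
Why: Proposed new method: 5 and PhB(OH)2 condense to 6, whose boron binds the aldehyde of 4 and delivers the ortho carbon through a closed six-membered transition state (Nagata-type boronic-acid-mediated ortho-hydroxyalkylation, polar Felkin–Anh sense) to the erythro benzodioxaborin 7; the boron of 7 then chelates the neighbouring oxirane oxygen in a bicyclo[3.2.1] borate cage where the aryloxy oxygen and the departing oxirane oxygen sit on the same boron, so back-side attack is geometrically excluded and O1–C2 forms on the face the oxirane oxygen leaves (SNi-type syn opening, as known for aryl borates with aryl oxiranes), turning the trans-oxirane into the 2,3-cis pyran with retention at C2 and untouched C3 while boron slips onto O3/O4 as the cis-fused dioxaborolane; a looser benzylic cation would close the same way because the cage holds O3 axial and the aryl group then takes the equatorial site.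

Step 4
Reactants: 8 (2R,3R,4R)-5,7-bis(benzyloxy)-2-[3,4-bis(benzyloxy)phenyl]chromane-3,4-diyl phenylboronate
Product: 9 2-{(2R,3R,4S)-5,7-bis(benzyloxy)-2-[3,4-bis(benzyloxy)phenyl]-3-hydroxychroman-4-yl}acetic acid (tetra-O-benzyl-4β-carboxymethylepicatechin)
Conditions: AcOH (1.5 equiv), iPr2NEt (3.1 equiv), Me3SiOTf (3.5 equiv), CH2Cl2, 20 °C, 1 h; then 8, −78 → −40 °C; aq. citric acid/THF work-up
Reagents that add atoms: acetic acid CC(=O)O
Why: In this SN1-type Mukaiyama alkylation Me3SiOTf ionises the strongly activated benzylic C4–O(boron) bond and CH2=C(OSiMe3)2, made in the flask from acetic acid by soft enolisation, attacks axially from the β face anti to the axial 3-O-boryl group, which sets C4 as 4β (3,4-trans, 4S), and the work-up frees the acid and the 3-OH.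

Step 5
Reactants: 8 (2R,3R,4R)-5,7-bis(benzyloxy)-2-[3,4-bis(benzyloxy)phenyl]chromane-3,4-diyl phenylboronate; 9 tetra-O-benzyl-4β-carboxymethylepicatechin
Product: 10 octa-O-benzyl epicatechin-(4β→8)-4β-carboxymethylepicatechin [upper unit 2R,3R,4R; lower unit 2R,3R,4S]
Conditions: 9 (3 equiv), Me3SiOTf (20 mol %), CH2Cl2, −78 °C, 8 added over 2 h, → −30 °C; pH 4 buffer work-up; surplus 9 recovered
Reagents that add atoms: none
Why: In this Friedel–Crafts type flavan C4→C8 coupling the C4 cation from 8 is attacked by C8 of 9, the position that reacts in benzylated flavan-3-ols, from the β face anti to the 3-oxygen, so the new C4 is 4β (3,4-trans, 4R), while slow addition into excess 9 suppresses self-condensation of 8 and pairing two enantioenriched units sends the minor enantiomer into separable diastereomers.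

Step 6
Reactants: 10 octa-O-benzyl epicatechin-(4β→8)-4β-carboxymethylepicatechin
Product: 11 epicatechin-(4β→8)-4β-carboxymethylepicatechin (CNP0190976.1)
Conditions: H2 (1 atm), Pd(OH)2/C, THF/MeOH/H2O, 20 °C; Sephadex LH-20
Reagents that add atoms: none
Why: Heterogeneous hydrogenolysis removes the eight benzyl aryl ethers, while the interflavan C–C bond, the pyran C2–O bonds, the acid and all six stereocentres are inert under these neutral conditions.

## Compound list
1 | 3,4-bis(benzyloxy)benzaldehyde | O=Cc1ccc(OCc2ccccc2)c(OCc2ccccc2)c1 | starting material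
2 | (triphenylphosphoranylidene)acetaldehyde | O=CC=P(c1ccccc1)(c1ccccc1)c1ccccc1 | starting material
3 | (E)-3-[3,4-bis(benzyloxy)phenyl]prop-2-enal | O=C/C=C/c1ccc(OCc2ccccc2)c(OCc2ccccc2)c1 | intermediate
4 | (2S,3R)-3-[3,4-bis(benzyloxy)phenyl]oxirane-2-carbaldehyde, trans | O=C[C@H]1O[C@@H]1c1ccc(OCc2ccccc2)c(OCc2ccccc2)c1 | intermediate
5 | 3,5-bis(benzyloxy)phenol | Oc1cc(OCc2ccccc2)cc(OCc2ccccc2)c1 | starting material
6 | 3,5-bis(benzyloxy)phenyl hydrogen phenylboronate (not isolated) | OB(c1ccccc1)Oc1cc(OCc2ccccc2)cc(OCc2ccccc2)c1 | intermediate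
7 | (4R)-5,7-bis(benzyloxy)-4-{(2R,3R)-3-[3,4-bis(benzyloxy)phenyl]oxiran-2-yl}-2-phenyl-4H-1,3,2-benzodioxaborinine, erythro (not isolated) | c1ccccc1B1Oc2cc(OCc3ccccc3)cc(OCc3ccccc3)c2[C@@H](O1)[C@H]1O[C@@H]1c1ccc(OCc2ccccc2)c(OCc2ccccc2)c1 | intermediate
8 | (2R,3R,4R)-5,7-bis(benzyloxy)-2-[3,4-bis(benzyloxy)phenyl]chromane-3,4-diyl phenylboronate, 2,3-cis-3,4-cis (aryl, O3 and O4 all α) | c1ccccc1B2O[C@@H]1c3c(OCc4ccccc4)cc(OCc4ccccc4)cc3O[C@H](c3ccc(OCc4ccccc4)c(OCc4ccccc4)c3)[C@@H]1O2 | intermediate
9 | 2-{(2R,3R,4S)-5,7-bis(benzyloxy)-2-[3,4-bis(benzyloxy)phenyl]-3-hydroxychroman-4-yl}acetic acid, 2,3-cis-3,4-trans | O=C(O)C[C@H]1c2c(OCc3ccccc3)cc(OCc3ccccc3)cc2O[C@H](c2ccc(OCc3ccccc3)c(OCc3ccccc3)c2)[C@@H]1O | intermediate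
10 | octa-O-benzyl epicatechin-(4β→8)-4β-carboxymethylepicatechin | O=C(O)C[C@H]1c2c(OCc3ccccc3)cc(OCc3ccccc3)c([C@H]3c4c(OCc5ccccc5)cc(OCc5ccccc5)cc4O[C@H](c4ccc(OCc5ccccc5)c(OCc5ccccc5)c4)[C@@H]3O)c2O[C@H](c2ccc(OCc3ccccc3)c(OCc3ccccc3)c2)[C@@H]1O | intermediate
11 | epicatechin-(4β→8)-4β-carboxymethylepicatechin (CNP0190976.1) | O=C(O)C[C@H]1c2c(O)cc(O)c([C@H]3c4c(O)cc(O)cc4O[C@H](c4ccc(O)c(O)c4)[C@@H]3O)c2O[C@H](c2ccc(O)c(O)c2)[C@@H]1O | target

## Step count and weak points
Total step count: 6. Longest linear sequence: 6 (steps 1 to 6). Compound 8 is used twice, in steps 4 and 5.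

**Step 3 (most likely to fail).**
- Failure modes: the electron-rich phenol may attack the benzylic oxirane carbon through carbon. The activated oxirane may undergo a 1,2-hydride shift. Retention may leak if the phenol oxygen leaves boron too early.

**Step 5.**
- Failure modes: 8 carries its own nucleophilic C8 and may oligomerise. The free acid may slow the coupling.
- The fallback sets out from 8 (with 9) and comes back at 11.
- N-bromosuccinimide (1 equiv, CH2Cl2, −78 °C) blocks C8 and gives the 8-bromo boronate F1, which can act only as the electrophile.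
- It is therefore coupled 1:1 with 9 (BF3·OEt2, −78 °C) to the bromo dimer F2.
- Hydrogenolysis over Pd(OH)2/C with Et3N removes the bromine together with the benzyl groups and gives 11.

**Step 2.**
- Failure modes: the electron-rich epoxy aldehyde may not survive aqueous peroxide and the amine, or the selectivity may be lower than for plain cinnamaldehyde.
- The fallback sets out from 3 and comes back at 4.
- iBu2AlH reduces 3 to the cinnamyl alcohol F3.
- Katsuki–Sharpless epoxidation (Ti(OiPr)4, D-(−)-diethyl tartrate, tBuOOH, 4 Å MS, −20 °C) gives the (2R,3R)-epoxy alcohol F4.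
- SO3·pyridine, DMSO and Et3N oxidise it under non-aqueous conditions to 4, which is used crude.

## Further compounds
F1 | step 5 | (2R,3R,4R)-5,7-bis(benzyloxy)-2-[3,4-bis(benzyloxy)phenyl]-8-bromochromane-3,4-diyl phenylboronate | c1ccccc1B2O[C@@H]1c3c(OCc4ccccc4)cc(OCc4ccccc4)c(Br)c3O[C@H](c3ccc(OCc4ccccc4)c(OCc4ccccc4)c3)[C@@H]1O2
F2 | step 5 | octa-O-benzyl 8-bromoepicatechin-(4β→8)-4β-carboxymethylepicatechin | O=C(O)C[C@H]1c2c(OCc3ccccc3)cc(OCc3ccccc3)c([C@H]3c4c(OCc5ccccc5)cc(OCc5ccccc5)c(Br)c4O[C@H](c4ccc(OCc5ccccc5)c(OCc5ccccc5)c4)[C@@H]3O)c2O[C@H](c2ccc(OCc3ccccc3)c(OCc3ccccc3)c2)[C@@H]1O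
F3 | step 2 | (E)-3-[3,4-bis(benzyloxy)phenyl]prop-2-en-1-ol | OC/C=C/c1ccc(OCc2ccccc2)c(OCc2ccccc2)c1
F4 | step 2 | {(2R,3R)-3-[3,4-bis(benzyloxy)phenyl]oxiran-2-yl}methanol | OC[C@H]1O[C@@H]1c1ccc(OCc2ccccc2)c(OCc2ccccc2)c1
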